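Decide first which set-ups the earlier readings may speak for, and treat the others separately.

in all of them: starting material 0.30 M
- autumn: coupling partner 0.60 M; second reagent 0.36 M; third reagent 0.30 M; run made earlier
- dawn: coupling partner 0.60 M; second reagent 0.36 M; third reagent 0.42 M; run made earlier
- midnight: coupling partner 0.60 M; second reagent 0.36 M; third reagent 0.66 M; run made earlier
- dusk: coupling partner 1.2 M; second reagent 0.36 M; third reagent 0.30 M; run made earlier
- zeta: coupling partner 0.600 M; second reagent 0.360 M; third reagent 0.300 M; a closed flask charged with all of it at once and left for 3.0 min; time 3.0 min
- gamma: coupling partner 0.600 M; second reagent 0.360 M; third reagent 0.300 M; one stirred flow tank at steady state, fed with the mixture as stated, mean residence time 30.0 min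
- eta: coupling partner 0.600 M; second reagent 0.360 M; third reagent 0.300 M; a single well-mixed tank run continuously and read at steady state, 3.0 min in it on average
- theta: coupling partner 0.600 M; second reagent 0.360 M; third reagent 0.300 M (fed, over 1.50 min); all but third reagent at the start; third reagent goes in evenly over 1.50 min, the run ends at 3.0 min; time 3.0 min

| run | time / s | target / % | side product / % |
|---|---|---|---|
| autumn | 10.0 | 0 | 5.7 |
| autumn | 20.0 | 1.1 | 10.2 |
| autumn | 40.0 | 0 | 18.3 |
| autumn | 60.0 | 1.2 | 25.7 |
| autumn | 80.0 | 0.4 | 31.7 |
| autumn | 120 | 2.4 | 39.6 |
| dawn | 20.0 | 0 | 10.4 |
| dawn | 40.0 | 0.7 | 19.7 |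
| dawn | 50.0 | 1.7 | 22.8 |
| dawn | 80.0 | 0 | 31.0 |
| dawn | 90.0 | 1.2 | 35.0 |
| dawn | 120 | 0.3 | 40.3 |
| midnight | 10.0 | 0 | 6.3 |
| midnight | 20.0 | 0 | 10.9 |
| midnight | 40.0 | 0.9 | 19.8 |
| midnight | 60.0 | 0.3 | 25.2 |
| midnight | 80.0 | 0 | 31.4 |
| midnight | 120 | 0 | 39.6 |
| dusk | 10.0 | 0 | 5.7 |
| dusk | 15.0 | 0 | 7.3 |
| dusk | 30.0 | 0 | 15.8 |
| dusk | 60.0 | 0.3 | 24.9 |
| dusk | 120 | 2.1 | 37.5 |

(each reading ± 1 percentage point)

- the stated concentrations are those of everything mixed, before any reaction; amounts are the same in each set-up
- the feed brings no volume worth counting
- the earlier runs were made in a closed, stirred flask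

- the set-up with the highest share of target in all that became target or side product, at the outlet or at the end ("none" if the first two lie within 2 percentage points) (zeta / gamma / eta / theta / none)
- share of target in all that became target or side product, at the outlet or at the end, zeta
- share of target in all that became target or side product, at the outlet or at the end, gamma
- share of target in all that became target or side product, at the outlet or at the end, eta
- share of target in all that became target or side product, at the outlet or at the end, theta

Take as the zero of the scale a flask that makes no target, so the lower bound on the share is zero. For an upper mark, which is a reading and not a proof, take the autumn run at 120 s: 2.4 % target against 39.6 % side product gives a share of 5.71 %. Tighten this by pooling the last readings of the earlier runs, which gives 2.97 %, still a reading with a scatter of 1 percentage point on each value.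

Now ask how far this bracket reaches. Let Q be the fraction of starting material found as side product at time t, and count Q as the whole loss. The autumn run reads 0.252 /min for the side-product clock, the pseudo-first-order constant ln(1/(1−Q))/t. Multiply it by the time to get the count n. The last autumn reading stands at n = 0.504, while zeta, eta and theta stand at 0.756, a modest step beyond it. Gamma, with ten times that stay, stands at 7.56, so my bracket does not bind gamma.

The forecast gives zeta 2 %, gamma 2.5 %, eta 2 %, theta 2.5 % and best none, on this ground: "The data do not separate the set-ups". Its values lie inside the bracket. I part from it on gamma, where I would commit to no such number.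

The flask gives zeta 0.421 %, gamma 18.7 %, eta 5.90 %, theta 1.69 %, and the best is gamma.

    starting material + coupling partner → intermediate A (k = 0.00330 /M/s)
    second reagent + intermediate A → intermediate B (k = 0.0110 /M/s)
    third reagent + intermediate B → target (k = 0.130 /M/s)
    starting material + second reagent → side product (k = 0.0170 /M/s)
    third reagent → decomposed reagent (k = 0.0440 /s)

The back-mixing and the longer stay are the main reason for gamma's share: without them it falls from 18.7 % to 0.421 %. Gamma's share stands above the bracket. Put the clock into a tank balance, c = cA/(1+n), with cA the charged starting material. For gamma it gives 0.0350 M of starting material, where the tank holds 0.0382 M. For eta it leaves 56.9 %, where the outlet holds 48.6 %.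

The earlier runs and the new flask are simulated for substances that don't exist, and the scatter is random.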